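**Strategy**

Everything rests on building the 5-hydroxyindole (ring system A) last, on the finished tetramethoxyphenyl–6-prenylindole core. In ring A the C5 hydroxyl sits para to C7a, the carbon that carries N1; this 1,4-pattern is a masked 2-aminofuran (furan C2 becomes C7a, furan C5 becomes C5, the ring oxygen becomes the phenol). Heating a tertiary propargylic alcohol that bears an ethynyl group, the central aryl ring and a CH2–N(Boc)(2-furyl) arm triggers an intramolecular furan–alkyne cycloaddition forming C3a–C7a and C4–C5; bridge opening, dehydration and thermal Boc loss then deliver the target itself, because indole B is left unprotected in the precursor.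

Key step: step 11

Remark: prenyl bromide, 3-(trimethylsilyl)propynal and tributyl(iodomethyl)stannane are taken as purchased materials; "prenyl" means 3-methylbut-2-en-1-yl.
Remark: a salt that is only the conjugate base of a numbered compound (N-sodio species, lithium alkoxide before quench) is treated as that compound; carbon–metal species and covalent intermediates carry their own numbers.
Remark: the N-silyl group of indole B is removed before the thermal step, together with the alkynyl silane, because an N–Si bond is unreliable at 180 °C in the presence of the water and phenol that the cascade releases; this also removes the need for a final deprotection.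

**Route**

Step 1
Reactants: 1 6-bromoindole
Product: 2 6-bromo-1-(triisopropylsilyl)-1H-indole
Conditions: NaH, THF, 0 °C; TIPSCl, 0 °C → rt
Reagents that add atoms: chlorotriisopropylsilane (TIPSCl), CC(C)[Si](Cl)(C(C)C)C(C)C
Why: Deprotonation of the indole N–H and N-silylation (standard N-protection) installs a bulky group that tolerates organolithium reagents, shields C2 from lithiation and leaves C3 as the site of later electrophilic bromination.

Step 2
Reactants: 2 6-bromo-1-(triisopropylsilyl)-1H-indole; 3 prenyl bromide (1-bromo-3-methylbut-2-ene)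
Product: 5 6-(3-methylbut-2-en-1-yl)-1-(triisopropylsilyl)-1H-indole, via 6-lithio-1-(triisopropylsilyl)-1H-indole 4 (not isolated)
Conditions: t-BuLi (2.1 equiv), THF, −78 °C; then 3, −78 °C → rt
Reagents that add atoms: none
Why: Bromine–lithium exchange at C6 is faster than any deprotonation, and the aryllithium is alkylated at the unhindered CH2 terminus of the primary allylic bromide (SN2 allylation), which should give the linear prenyl group.

Step 3
Reactants: 5 6-(3-methylbut-2-en-1-yl)-1-(triisopropylsilyl)-1H-indole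
Product: 6 3-bromo-6-(3-methylbut-2-en-1-yl)-1-(triisopropylsilyl)-1H-indole
Conditions: NBS, THF, −78 → 0 °C, dark
Reagents that add atoms: N-bromosuccinimide (NBS), O=C1CCC(=O)N1Br
Why: Electrophilic aromatic bromination of an N-silylindole goes irreversibly at C3, its most nucleophilic carbon, whereas bromonium formation at the trisubstituted olefin is reversible in an aprotic medium that offers no nucleophile.

Step 4
Reactants: 7 1,2,4,5-tetramethoxybenzene; 6 3-bromo-6-(3-methylbut-2-en-1-yl)-1-(triisopropylsilyl)-1H-indole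
Product: 10 6-(3-methylbut-2-en-1-yl)-3-(2,3,5,6-tetramethoxyphenyl)-1-(triisopropylsilyl)-1H-indole, via (2,3,5,6-tetramethoxyphenyl)lithium 8 (not isolated), via (2,3,5,6-tetramethoxyphenyl)zinc chloride 9 (not isolated)
Conditions: 7, n-BuLi, THF, 0 °C → rt; ZnCl2, 0 °C → rt; then 6, Pd2(dba)3 (cat.), SPhos, THF, 60 °C
Reagents that add atoms: none
Why: Directed ortho-lithiation between two methoxy groups, transmetalation to zinc and Negishi cross-coupling under zerovalent palladium with a bulky biaryl phosphine, which suits di-ortho-substituted arylzinc partners, should join the central ring to C3 of indole B.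

Step 5
Reactants: 10 6-(3-methylbut-2-en-1-yl)-3-(2,3,5,6-tetramethoxyphenyl)-1-(triisopropylsilyl)-1H-indole; 11 3-(trimethylsilyl)propynal
Product: 13 racemic 1-{2,3,5,6-tetramethoxy-4-[6-(3-methylbut-2-en-1-yl)-1-(triisopropylsilyl)-1H-indol-3-yl]phenyl}-3-(trimethylsilyl)prop-2-yn-1-ol, via {2,3,5,6-tetramethoxy-4-[6-(3-methylbut-2-en-1-yl)-1-(triisopropylsilyl)-1H-indol-3-yl]phenyl}lithium 12 (not isolated)
Conditions: n-BuLi (1.1 equiv), THF, −20 → 0 °C; then 11, −78 °C; H2O quench
Reagents that add atoms: none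
Why: The last hydrogen of the central ring lies between two methoxy groups, so directed ortho-metalation should outpace deprotonation elsewhere, and the aryllithium adds 1,2 to the non-enolizable ynal; the carbinol center forms as a racemate and is removed by oxidation in step 6.

Step 6
Reactants: 13 racemic 1-{2,3,5,6-tetramethoxy-4-[6-(3-methylbut-2-en-1-yl)-1-(triisopropylsilyl)-1H-indol-3-yl]phenyl}-3-(trimethylsilyl)prop-2-yn-1-ol
Product: 14 1-{2,3,5,6-tetramethoxy-4-[6-(3-methylbut-2-en-1-yl)-1-(triisopropylsilyl)-1H-indol-3-yl]phenyl}-3-(trimethylsilyl)prop-2-yn-1-one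
Conditions: MnO2 (activated, excess), CH2Cl2, rt
Reagents that add atoms: none
Why: Activated MnO2 oxidizes benzylic–propargylic secondary alcohols to ynones under neutral conditions that should leave the olefin, both silyl groups and the electron-rich indole untouched.

Step 7
Reactants: 15 2-furoic acid
Product: 18 tert-butyl furan-2-ylcarbamate, via furan-2-carbonyl azide 16 (not isolated), via 2-isocyanatofuran 17 (not isolated)
Conditions: DPPA, Et3N, t-BuOH, rt then reflux
Reagents that add atoms: diphenylphosphoryl azide (DPPA), [N-]=[N+]=NP(=O)(Oc1ccccc1)Oc1ccccc1; tert-butanol, CC(C)(C)O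
Why: Curtius rearrangement: the acyl azide loses N2 on heating and the furyl isocyanate is trapped by tert-butanol as the Boc carbamate.

Step 8
Reactants: 18 tert-butyl furan-2-ylcarbamate; 19 tributyl(iodomethyl)stannane
Product: 20 tert-butyl furan-2-yl[(tributylstannyl)methyl]carbamate
Conditions: NaH, DMF, 0 °C; then 19, 0 °C → rt
Reagents that add atoms: none
Why: SN2 N-alkylation of the sodium carbamate by the primary iodide installs a stannylmethyl group that serves as a latent α-amino carbanion.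

Step 9
Reactants: 20 tert-butyl furan-2-yl[(tributylstannyl)methyl]carbamate; 14 1-{2,3,5,6-tetramethoxy-4-[6-(3-methylbut-2-en-1-yl)-1-(triisopropylsilyl)-1H-indol-3-yl]phenyl}-3-(trimethylsilyl)prop-2-yn-1-one
Product: 22 racemic tert-butyl furan-2-yl{2-hydroxy-2-{2,3,5,6-tetramethoxy-4-[6-(3-methylbut-2-en-1-yl)-1-(triisopropylsilyl)-1H-indol-3-yl]phenyl}-4-(trimethylsilyl)but-3-yn-1-yl}carbamate, via tert-butyl furan-2-yl(lithiomethyl)carbamate 21 (not isolated)
Conditions: 20, n-BuLi, THF, −78 °C; then 14, −78 °C; H2O quench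
Reagents that add atoms: none
Why: Tin–lithium exchange gives a carbamate-chelated α-aminomethyllithium that should add 1,2 to the ynone, which has no α-hydrogen to enolize and a silyl-blocked β-carbon; the tertiary carbinol center forms as a racemate, which does not matter because it becomes the sp2 carbon C3 of ring A in step 11.

Step 10
Reactants: 22 racemic tert-butyl furan-2-yl{2-hydroxy-2-{2,3,5,6-tetramethoxy-4-[6-(3-methylbut-2-en-1-yl)-1-(triisopropylsilyl)-1H-indol-3-yl]phenyl}-4-(trimethylsilyl)but-3-yn-1-yl}carbamate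
Product: 23 racemic tert-butyl furan-2-yl{2-hydroxy-2-{2,3,5,6-tetramethoxy-4-[6-(3-methylbut-2-en-1-yl)-1H-indol-3-yl]phenyl}but-3-yn-1-yl}carbamate
Conditions: TBAF (2.2 equiv), wet THF, 0 °C
Reagents that add atoms: none
Why: Fluoride-mediated desilylation should cleave both the alkynyl C–Si and the indole N–Si bond at 0 °C while the carbamate, the furan and the tertiary alcohol are left alone.

Step 11
Reactants: 23 racemic tert-butyl furan-2-yl{2-hydroxy-2-{2,3,5,6-tetramethoxy-4-[6-(3-methylbut-2-en-1-yl)-1H-indol-3-yl]phenyl}but-3-yn-1-yl}carbamate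
Product: 27 3-{2,3,5,6-tetramethoxy-4-[6-(3-methylbut-2-en-1-yl)-1H-indol-3-yl]phenyl}-1H-indol-5-ol, via oxanorbornadiene cycloadduct 24 (not isolated), via N-Boc indoline-3,5-diol 25 (not isolated), via N-Boc 5-hydroxyindole 26 (not isolated)
Conditions: o-dichlorobenzene (degassed, 0.05 M), microwave, 180 °C, sealed vial, argon
Reagents that add atoms: none
Why: On heating, the electron-rich N-Boc-2-aminofuran acts as the diene toward the tethered terminal alkyne in an intramolecular Diels–Alder reaction of a furan (closest known type: the thermal aminofuran–alkynol route to 5-hydroxyindoles), forming C3a–C7a and C4–C5 and giving oxanorbornadiene 24. The five-membered ring (N1, C2, C3, C3a, C7a) closes as the three-atom tether of this cycloaddition, in a 5-exo-dig sense, and the six-membered carbocycle closes by the concerted suprafacial [4+2] itself, helped by the fully substituted carbinol carbon in the tether. The carbamate nitrogen on C7a then expels the bridging oxygen, which stays on C5, and proton loss from C5 gives phenol 25; loss of water across C3–C2 aromatizes the pyrrole ring (26) and the hot medium expels isobutene and CO2 from the carbamate. No stereocenter survives, since the racemic carbinol center of 23 and the transient centers of 24 are erased on aromatization. The step needs regiocontrol, secured by the tether length and by the nitrogen at C7a so that the hydroxyl can only appear at C5, and chemoselectivity for the alkyne over the prenyl olefin and indole B, secured by intramolecularity.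

**Compound list**

1 | 6-bromoindole | Brc1ccc2cc[nH]c2c1 | starting material
2 | 6-bromo-1-(triisopropylsilyl)-1H-indole | Brc1ccc2ccn([Si](C(C)C)(C(C)C)C(C)C)c2c1 | intermediate
3 | prenyl bromide (1-bromo-3-methylbut-2-ene) | CC(C)=CCBr | starting material
4 | 6-lithio-1-(triisopropylsilyl)-1H-indole | [Li]c1ccc2ccn([Si](C(C)C)(C(C)C)C(C)C)c2c1 | intermediate (not isolated)
5 | 6-(3-methylbut-2-en-1-yl)-1-(triisopropylsilyl)-1H-indole | CC(C)=CCc1ccc2ccn([Si](C(C)C)(C(C)C)C(C)C)c2c1 | intermediate
6 | 3-bromo-6-(3-methylbut-2-en-1-yl)-1-(triisopropylsilyl)-1H-indole | CC(C)=CCc1ccc2c(Br)cn([Si](C(C)C)(C(C)C)C(C)C)c2c1 | intermediate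
7 | 1,2,4,5-tetramethoxybenzene | COc1cc(OC)c(OC)cc1OC | starting material
8 | (2,3,5,6-tetramethoxyphenyl)lithium | [Li]c1c(OC)c(OC)cc(OC)c1OC | intermediate (not isolated)
9 | (2,3,5,6-tetramethoxyphenyl)zinc chloride | Cl[Zn]c1c(OC)c(OC)cc(OC)c1OC | intermediate (not isolated)
10 | 6-(3-methylbut-2-en-1-yl)-3-(2,3,5,6-tetramethoxyphenyl)-1-(triisopropylsilyl)-1H-indole | COc1cc(OC)c(OC)c(-c2cn([Si](C(C)C)(C(C)C)C(C)C)c3cc(CC=C(C)C)ccc23)c1OC | intermediate
11 | 3-(trimethylsilyl)propynal | O=CC#C[Si](C)(C)C | starting material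
12 | {2,3,5,6-tetramethoxy-4-[6-(3-methylbut-2-en-1-yl)-1-(triisopropylsilyl)-1H-indol-3-yl]phenyl}lithium | [Li]c1c(OC)c(OC)c(-c2cn([Si](C(C)C)(C(C)C)C(C)C)c3cc(CC=C(C)C)ccc23)c(OC)c1OC | intermediate (not isolated)
13 | racemic 1-{2,3,5,6-tetramethoxy-4-[6-(3-methylbut-2-en-1-yl)-1-(triisopropylsilyl)-1H-indol-3-yl]phenyl}-3-(trimethylsilyl)prop-2-yn-1-ol | C[Si](C)(C)C#CC(O)c1c(OC)c(OC)c(-c2cn([Si](C(C)C)(C(C)C)C(C)C)c3cc(CC=C(C)C)ccc23)c(OC)c1OC | intermediate
14 | 1-{2,3,5,6-tetramethoxy-4-[6-(3-methylbut-2-en-1-yl)-1-(triisopropylsilyl)-1H-indol-3-yl]phenyl}-3-(trimethylsilyl)prop-2-yn-1-one | C[Si](C)(C)C#CC(=O)c1c(OC)c(OC)c(-c2cn([Si](C(C)C)(C(C)C)C(C)C)c3cc(CC=C(C)C)ccc23)c(OC)c1OC | intermediate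
15 | 2-furoic acid | O=C(O)c1ccco1 | starting material
16 | furan-2-carbonyl azide | [N-]=[N+]=NC(=O)c1ccco1 | intermediate (not isolated)
17 | 2-isocyanatofuran | O=C=Nc1ccco1 | intermediate (not isolated)
18 | tert-butyl furan-2-ylcarbamate | CC(C)(C)OC(=O)Nc1ccco1 | intermediate
19 | tributyl(iodomethyl)stannane | CCCC[Sn](CCCC)(CCCC)CI | starting material
20 | tert-butyl furan-2-yl[(tributylstannyl)methyl]carbamate | CCCC[Sn](CCCC)(CCCC)CN(C(=O)OC(C)(C)C)c1ccco1 | intermediate
21 | tert-butyl furan-2-yl(lithiomethyl)carbamate | [Li]CN(C(=O)OC(C)(C)C)c1ccco1 | intermediate (not isolated)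
22 | racemic tert-butyl furan-2-yl{2-hydroxy-2-{2,3,5,6-tetramethoxy-4-[6-(3-methylbut-2-en-1-yl)-1-(triisopropylsilyl)-1H-indol-3-yl]phenyl}-4-(trimethylsilyl)but-3-yn-1-yl}carbamate | C[Si](C)(C)C#CC(O)(CN(C(=O)OC(C)(C)C)c1ccco1)c1c(OC)c(OC)c(-c2cn([Si](C(C)C)(C(C)C)C(C)C)c3cc(CC=C(C)C)ccc23)c(OC)c1OC | intermediate
23 | racemic tert-butyl furan-2-yl{2-hydroxy-2-{2,3,5,6-tetramethoxy-4-[6-(3-methylbut-2-en-1-yl)-1H-indol-3-yl]phenyl}but-3-yn-1-yl}carbamate (key-step precursor) | C#CC(O)(CN(C(=O)OC(C)(C)C)c1ccco1)c1c(OC)c(OC)c(-c2c[nH]c3cc(CC=C(C)C)ccc23)c(OC)c1OC | intermediate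
24 | oxanorbornadiene cycloadduct (oxygen bridging C5 and C7a, olefins C3a=C4 and C6=C7, N-Boc, C3 hydroxyl and aryl; racemic, diastereomers not specified) | CC(C)(C)OC(=O)N1CC(O)(c2c(OC)c(OC)c(-c3c[nH]c4cc(CC=C(C)C)ccc34)c(OC)c2OC)C2=CC3C=CC12O3 | intermediate (not isolated)
25 | racemic tert-butyl 3,5-dihydroxy-3-{2,3,5,6-tetramethoxy-4-[6-(3-methylbut-2-en-1-yl)-1H-indol-3-yl]phenyl}indoline-1-carboxylate | CC(C)(C)OC(=O)N1CC(O)(c2c(OC)c(OC)c(-c3c[nH]c4cc(CC=C(C)C)ccc34)c(OC)c2OC)c2cc(O)ccc21 | intermediate (not isolated)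
26 | tert-butyl 5-hydroxy-3-{2,3,5,6-tetramethoxy-4-[6-(3-methylbut-2-en-1-yl)-1H-indol-3-yl]phenyl}-1H-indole-1-carboxylate | CC(C)(C)OC(=O)n1cc(-c2c(OC)c(OC)c(-c3c[nH]c4cc(CC=C(C)C)ccc34)c(OC)c2OC)c2cc(O)ccc21 | intermediate (not isolated)
27 | 3-{2,3,5,6-tetramethoxy-4-[6-(3-methylbut-2-en-1-yl)-1H-indol-3-yl]phenyl}-1H-indol-5-ol (no stereocenter) | COc1c(OC)c(-c2c[nH]c3ccc(O)cc23)c(OC)c(OC)c1-c1c[nH]c2cc(CC=C(C)C)ccc12 | target

**Summary**

Total step count: 11.
Longest linear sequence: 9 steps (steps 1, 2, 3, 4, 5, 6, 9, 10, 11, from 6-bromoindole); steps 7 and 8 form the two-step side branch to stannane 20.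

**Steps most likely to fail**

Step 11. The aminofuran may decompose or lose its Boc group before the crowded cycloaddition takes place, the di-ortho-methoxyaryl group may slow the cycloaddition, or bridge opening and dehydration may stop short of the indole. The fallback abandons the construction of ring A and brings it in ready-made by cross-coupling. It sets out from 10 and comes back at target 27. Purchased 5-hydroxyindole (Oc1ccc2[nH]ccc2c1) would be bis-silylated (NaH, TIPSCl, THF) to 5-(triisopropylsilyloxy)-1-(triisopropylsilyl)-1H-indole F1 and brominated at C3 (NBS, THF, −78 °C) to 3-bromo-5-(triisopropylsilyloxy)-1-(triisopropylsilyl)-1H-indole F2. Compound 10 would be lithiated as in step 5 to 12 and transmetalated with ZnCl2 to {2,3,5,6-tetramethoxy-4-[6-(3-methylbut-2-en-1-yl)-1-(triisopropylsilyl)-1H-indol-3-yl]phenyl}zinc chloride F3. Negishi coupling of F3 with F2 (Pd2(dba)3, SPhos, THF, 60 °C) should give the tris-silylated 1,4-bis(indol-3-yl)tetramethoxybenzene F4, and TBAF in THF would remove all three silyl groups to give 27.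

Step 9. 1,2-Addition to a ketone flanked by a 2,6-dimethoxyaryl ring may be slow, so that conjugate addition to the ynone or decay of the α-amino organolithium competes. The fallback reverses the order in which the two carbon groups are attached to the carbonyl carbon and avoids tin. It sets out from 18 and 10 and comes back at 23. Carbamate 18 would be N-alkylated (NaH, DMF) with purchased 2-chloro-N-methoxy-N-methylacetamide (CON(C)C(=O)CCl) to tert-butyl furan-2-yl{2-[methoxy(methyl)amino]-2-oxoethyl}carbamate F5. Aryllithium 12, made from 10 as in step 5, would be acylated by F5 at −78 °C to the α-amino ketone tert-butyl furan-2-yl(2-oxo-2-{2,3,5,6-tetramethoxy-4-[6-(3-methylbut-2-en-1-yl)-1-(triisopropylsilyl)-1H-indol-3-yl]phenyl}ethyl)carbamate F6. The small nucleophile ethynylmagnesium bromide (with anhydrous CeCl3, THF, −78 °C, to suppress enolization) should add to give the N-silylated terminal alkynol, racemic tert-butyl furan-2-yl{2-hydroxy-2-{2,3,5,6-tetramethoxy-4-[6-(3-methylbut-2-en-1-yl)-1-(triisopropylsilyl)-1H-indol-3-yl]phenyl}but-3-yn-1-yl}carbamate F7. TBAF in THF at 0 °C would remove the N-silyl group to give 23.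

Step 5. n-BuLi may deprotonate the benzylic–allylic CH2 of the prenyl group (or indole C2–H) in competition with ortho-lithiation, which would scramble the olefin position or give mixtures of addition products. The fallback makes the central ring the electrophile, so that no strong base meets a prenylated compound. It sets out from 6 and 7 and comes back at 13. Bromide 6 would be converted by Miyaura borylation (B2pin2, PdCl2(dppf), KOAc, dioxane, 80 °C) to 6-(3-methylbut-2-en-1-yl)-3-(4,4,5,5-tetramethyl-1,3,2-dioxaborolan-2-yl)-1-(triisopropylsilyl)-1H-indole F8. Arene 7 would be dibrominated (Br2, CH2Cl2, 0 °C) to 1,4-dibromo-2,3,5,6-tetramethoxybenzene F9. One bromine–lithium exchange (n-BuLi, 1 equiv, THF, −78 °C) would give (4-bromo-2,3,5,6-tetramethoxyphenyl)lithium F10, which DMF traps as 4-bromo-2,3,5,6-tetramethoxybenzaldehyde F11. Suzuki–Miyaura coupling of F8 with F11 (Pd(OAc)2, SPhos, K3PO4, toluene/H2O, 80 °C) should give 2,3,5,6-tetramethoxy-4-[6-(3-methylbut-2-en-1-yl)-1-(triisopropylsilyl)-1H-indol-3-yl]benzaldehyde F12. Addition of lithium (trimethylsilyl)acetylide F13 (from trimethylsilylacetylene and n-BuLi, THF, −78 °C) to F12 would give 13.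

**Further compounds**

F1 | step 11 | 5-(triisopropylsilyloxy)-1-(triisopropylsilyl)-1H-indole | CC(C)[Si](Oc1ccc2c(ccn2[Si](C(C)C)(C(C)C)C(C)C)c1)(C(C)C)C(C)C
F2 | step 11 | 3-bromo-5-(triisopropylsilyloxy)-1-(triisopropylsilyl)-1H-indole | CC(C)[Si](Oc1ccc2c(c1)c(Br)cn2[Si](C(C)C)(C(C)C)C(C)C)(C(C)C)C(C)C
F3 | step 11 | {2,3,5,6-tetramethoxy-4-[6-(3-methylbut-2-en-1-yl)-1-(triisopropylsilyl)-1H-indol-3-yl]phenyl}zinc chloride | Cl[Zn]c1c(OC)c(OC)c(-c2cn([Si](C(C)C)(C(C)C)C(C)C)c3cc(CC=C(C)C)ccc23)c(OC)c1OC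
F4 | step 11 | 3-{2,3,5,6-tetramethoxy-4-[6-(3-methylbut-2-en-1-yl)-1-(triisopropylsilyl)-1H-indol-3-yl]phenyl}-5-(triisopropylsilyloxy)-1-(triisopropylsilyl)-1H-indole | COc1c(OC)c(-c2cn([Si](C(C)C)(C(C)C)C(C)C)c3ccc(O[Si](C(C)C)(C(C)C)C(C)C)cc23)c(OC)c(OC)c1-c1cn([Si](C(C)C)(C(C)C)C(C)C)c2cc(CC=C(C)C)ccc12
F5 | step 9 | tert-butyl furan-2-yl{2-[methoxy(methyl)amino]-2-oxoethyl}carbamate | CON(C)C(=O)CN(C(=O)OC(C)(C)C)c1ccco1
F6 | step 9 | tert-butyl furan-2-yl(2-oxo-2-{2,3,5,6-tetramethoxy-4-[6-(3-methylbut-2-en-1-yl)-1-(triisopropylsilyl)-1H-indol-3-yl]phenyl}ethyl)carbamate | CC(C)(C)OC(=O)N(CC(=O)c1c(OC)c(OC)c(-c2cn([Si](C(C)C)(C(C)C)C(C)C)c3cc(CC=C(C)C)ccc23)c(OC)c1OC)c1ccco1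
F7 | step 9 | racemic tert-butyl furan-2-yl{2-hydroxy-2-{2,3,5,6-tetramethoxy-4-[6-(3-methylbut-2-en-1-yl)-1-(triisopropylsilyl)-1H-indol-3-yl]phenyl}but-3-yn-1-yl}carbamate | C#CC(O)(CN(C(=O)OC(C)(C)C)c1ccco1)c1c(OC)c(OC)c(-c2cn([Si](C(C)C)(C(C)C)C(C)C)c3cc(CC=C(C)C)ccc23)c(OC)c1OC
F8 | step 5 | 6-(3-methylbut-2-en-1-yl)-3-(4,4,5,5-tetramethyl-1,3,2-dioxaborolan-2-yl)-1-(triisopropylsilyl)-1H-indole | CC(C)=CCc1ccc2c(B3OC(C)(C)C(C)(C)O3)cn([Si](C(C)C)(C(C)C)C(C)C)c2c1
F9 | step 5 | 1,4-dibromo-2,3,5,6-tetramethoxybenzene | COc1c(Br)c(OC)c(OC)c(Br)c1OC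
F10 | step 5 | (4-bromo-2,3,5,6-tetramethoxyphenyl)lithium | [Li]c1c(OC)c(OC)c(Br)c(OC)c1OC
F11 | step 5 | 4-bromo-2,3,5,6-tetramethoxybenzaldehyde | O=Cc1c(OC)c(OC)c(Br)c(OC)c1OC
F12 | step 5 | 2,3,5,6-tetramethoxy-4-[6-(3-methylbut-2-en-1-yl)-1-(triisopropylsilyl)-1H-indol-3-yl]benzaldehyde | O=Cc1c(OC)c(OC)c(-c2cn([Si](C(C)C)(C(C)C)C(C)C)c3cc(CC=C(C)C)ccc23)c(OC)c1OC
F13 | step 5 | lithium (trimethylsilyl)acetylide | [Li]C#C[Si](C)(C)C
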